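**Plan**

1. Numbering: eight-membered ring C1 (CH–OAc), C2 (CH2), C3 (CH–CH3), C4 and C5 (cyclopropane CH, C4 next to C3), C6 and C7 (butenolide α- and β-carbon), C8 (CH with the side chain); C9 is the cyclopropane CH2.
2. Enabling feature: C1 (oxygenated) and C4 are linked through C2–C3, and the other four ring atoms are two two-carbon arms (C5–C6 on C4, C8–C7 on C1) that meet at the butenolide bond C6–C7. The cyclooctane is therefore the [3,3] ring-expansion product of a cyclobutane C1–C2–C3–C4 with cis alkenyl groups on C1 (with O) and C4.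
3. Retrosynthetic cuts, in order: side-chain C–OOH (ene reaction); acetate; C6=C7 alkene and lactone C–O (the arms on C6 and C7 become CH2O groups); cyclopropane C4–C9–C5 (to a Z-alkene); C6–C7 with re-closure of C1–C4 (anionic oxy-Cope); C1–C8 (alkenyllithium plus cyclobutanone); cyclobutane bonds C2–C3 and C1–C4 ([2+2]).
4. Forward: an asymmetric [2+2] makes the four-membered ring, the (R)-citronellal-derived alkenyl fragment is added at C1, ring expansion gives the cyclooctenone, then cyclopropane, lactone, butenolide alkene, acetate and hydroperoxide follow.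
5. Stereochemistry: C3 from the catalytic asymmetric [2+2]; the side-chain methine from (R)-citronellal; C8 by equilibration next to the ketone; C1 by hydride attack anti to the C8 substituent; C4/C5 by hydroxyl-directed cyclopropanation of the Z-alkene; the side-chain E-alkene from the ene reaction.

Key step: step 13

Assumption: the facial sense of the (R,R)-TADDOL–titanium catalyst in step 6 is taken to be the one that gives the (1R,4R) adduct; both antipodes of the diol are available, so the other one is used should the sense be opposite.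

**Fragment 1: alkenylstannane**

Step 1
Reactants: 1 (R)-citronellal
Product: 3 (3R)-3,7-dimethyloct-6-en-1-yne, via alkenyl nonaflate 2 (not isolated)
Conditions: C4F9SO2F, P2-Et phosphazene base (2.2 equiv), DMF, −20 °C → rt
Reagents that add atoms: none
Why: One-pot enol nonaflation–elimination of an enolisable aldehyde to the terminal alkyne (O-sulfonylation of the enolate, then base-induced loss of nonaflate), which involves only the two aldehyde-end carbons and should leave the methyl-bearing centre untouched.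

Step 2
Reactants: 3 (3R)-3,7-dimethyloct-6-en-1-yne
Product: 5 ethyl (4R)-4,8-dimethylnon-7-en-2-ynoate, via lithium acetylide 4 (not isolated)
Conditions: n-BuLi, THF, −78 °C; ClCO2Et, −78 → 0 °C
Reagents that add atoms: ethyl chloroformate, CCOC(=O)Cl
Why: C-acylation of a lithium acetylide with a chloroformate gives the 2-alkynoate, whose ester carbon becomes the lactone CH2 on C7.

Step 3
Reactants: 5 ethyl (4R)-4,8-dimethylnon-7-en-2-ynoate
Product: 6 ethyl (2E,4R)-4,8-dimethyl-3-(trimethylstannyl)nona-2,7-dienoate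
Conditions: Me3Sn(PhS)CuLi, MeOH (1.7 equiv), THF, −100 → −78 °C
Reagents that add atoms: lithium (phenylthio)(trimethylstannyl)cuprate, [Li+].C[Sn](C)(C)[Cu-]Sc1ccccc1
Why: Stannylcupration of a 2-alkynoate places tin on the β-carbon by syn addition, and trapping the kinetic adduct with methanol at low temperature should give the E isomer (tin trans to the ester), the geometry later needed at C8=C7.

Step 4
Reactants: 6 ethyl (2E,4R)-4,8-dimethyl-3-(trimethylstannyl)nona-2,7-dienoate
Product: 7 (2E,4R)-4,8-dimethyl-3-(trimethylstannyl)nona-2,7-dien-1-ol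
Conditions: iBu2AlH (2.3 equiv), CH2Cl2, −78 °C
Reagents that add atoms: none
Why: 1,2-Reduction of an enoate to the allylic alcohol by an aluminium hydride, which leaves the C–Sn bond and the alkene geometry unchanged.

Step 5
Reactants: 7 (2E,4R)-4,8-dimethyl-3-(trimethylstannyl)nona-2,7-dien-1-ol
Product: 8 tert-butyl{[(2E,4R)-4,8-dimethyl-3-(trimethylstannyl)nona-2,7-dien-1-yl]oxy}diphenylsilane
Conditions: TBDPSCl, imidazole, DMF, rt
Reagents that add atoms: tert-butyl(chloro)diphenylsilane, CC(C)(C)[Si](Cl)(c1ccccc1)c1ccccc1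
Why: Silylation of a primary alcohol gives a robust ether that tolerates organolithium, KH and the later selective removal of the other silyl group.

**Fragment 2: cyclobutanone**

Step 6
Reactants: 9 3-[(2E)-but-2-enoyl]-1,3-oxazolidin-2-one; 10 1,1-bis(methylsulfanyl)ethene
Product: 11 3-{[(1R,4R)-4-methyl-2,2-bis(methylsulfanyl)cyclobutyl]carbonyl}-1,3-oxazolidin-2-one
Conditions: TiCl2(OiPr)2 (10 mol %), (R,R)-TADDOL (11 mol %), 4 Å molecular sieves, toluene–hexane, 0 °C
Reagents that add atoms: none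
Why: Lewis acid-catalysed asymmetric [2+2] cycloaddition of a ketene dithioacetal with a chelated enoyl imide, in which the CH2 terminus adds to the β-carbon and the titanium enolate closes onto the thionium carbon, so the E-crotonoyl geometry becomes the trans methyl/acyl relationship and the chiral titanium diolate selects the enantioface that makes the methyl-bearing carbon (later C3) R.

Step 7
Reactants: 11 3-{[(1R,4R)-4-methyl-2,2-bis(methylsulfanyl)cyclobutyl]carbonyl}-1,3-oxazolidin-2-one
Product: 12 [(1R,4R)-4-methyl-2,2-bis(methylsulfanyl)cyclobutyl]methanol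
Conditions: LiBH4, MeOH (1 equiv), THF, 0 °C
Reagents that add atoms: none
Why: Reductive cleavage of an N-acyl oxazolidinone by borohydride gives the primary alcohol while the dithioketal keeps the future C1 carbonyl masked.

Step 8
Reactants: 12 [(1R,4R)-4-methyl-2,2-bis(methylsulfanyl)cyclobutyl]methanol
Product: 14 ethyl (2E)-3-[(1R,4R)-4-methyl-2,2-bis(methylsulfanyl)cyclobutyl]prop-2-enoate, via aldehyde 13 (not isolated)
Conditions: (COCl)2, DMSO, CH2Cl2, −78 °C; Et3N; then Ph3P=CHCO2Et, −78 °C → rt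
Reagents that add atoms: ethyl (triphenylphosphoranylidene)acetate, CCOC(=O)C=P(c1ccccc1)(c1ccccc1)c1ccccc1
Why: One-pot Swern oxidation–Wittig olefination with a stabilised ylide should give the E-enoate without isolating the aldehyde, which is prone to epimerisation and thiolate loss, and any epimerisation next to the formyl group converges on the trans ring isomer.

Step 9
Reactants: 14 ethyl (2E)-3-[(1R,4R)-4-methyl-2,2-bis(methylsulfanyl)cyclobutyl]prop-2-enoate
Product: 15 (2E)-3-[(1R,4R)-4-methyl-2,2-bis(methylsulfanyl)cyclobutyl]prop-2-en-1-ol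
Conditions: iBu2AlH (2.3 equiv), CH2Cl2, −78 °C
Reagents that add atoms: none
Why: 1,2-Reduction of the enoate gives the E-allylic alcohol whose carbinol carbon is the future lactone carbonyl carbon on C6.

Step 10
Reactants: 15 (2E)-3-[(1R,4R)-4-methyl-2,2-bis(methylsulfanyl)cyclobutyl]prop-2-en-1-ol
Product: 16 tert-butyl(dimethyl){[(2E)-3-[(1R,4R)-4-methyl-2,2-bis(methylsulfanyl)cyclobutyl]prop-2-en-1-yl]oxy}silane
Conditions: TBSCl, imidazole, DMF, rt
Reagents that add atoms: tert-butyl(chloro)dimethylsilane, CC(C)(C)[Si](C)(C)Cl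
Why: Silylation of the primary allylic alcohol gives an ether that is non-coordinating in the later cyclopropanation and more acid-labile than the TBDPS ether on the other arm.

Step 11
Reactants: 16 tert-butyl(dimethyl){[(2E)-3-[(1R,4R)-4-methyl-2,2-bis(methylsulfanyl)cyclobutyl]prop-2-en-1-yl]oxy}silane
Product: 17 (2R,3R)-2-[(1E)-3-{[tert-butyl(dimethyl)silyl]oxy}prop-1-en-1-yl]-3-methylcyclobutan-1-one
Conditions: HgCl2, CaCO3, MeCN–H2O (4:1), rt
Reagents that add atoms: water, O
Why: Thiophilic metal-assisted hydrolysis of the dithioketal under carbonate buffering unmasks the cyclobutanone, and the trans 2,3-arrangement is the thermodynamic one at the enolisable α-carbon.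

**Coupling and key step**

Step 12
Reactants: 8 tert-butyl{[(2E,4R)-4,8-dimethyl-3-(trimethylstannyl)nona-2,7-dien-1-yl]oxy}diphenylsilane; 17 (2R,3R)-2-[(1E)-3-{[tert-butyl(dimethyl)silyl]oxy}prop-1-en-1-yl]-3-methylcyclobutan-1-one
Product: 19 (1S,2R,3R)-2-[(1E)-3-{[tert-butyl(dimethyl)silyl]oxy}prop-1-en-1-yl]-1-[(2E,4R)-1-{[tert-butyl(diphenyl)silyl]oxy}-4,8-dimethylnona-2,7-dien-3-yl]-3-methylcyclobutan-1-ol, via alkenyllithium 18 (not isolated)
Conditions: 8 (1.15 equiv), MeLi (1.1 equiv), THF, −78 → −30 °C; then 17, −78 °C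
Reagents that add atoms: none
Why: Tin–lithium exchange with retention of alkene geometry followed by 1,2-addition to the strained, poorly enolisable cyclobutanone, where attack along the pseudo-axial trajectory of the puckered ring, anti to the C3 methyl group and syn to the pseudo-equatorial alkenyl group on C4, is expected to set C1 with the two alkenyl groups cis, any C1 epimer being removed by chromatography.

Step 13
Reactants: 19 (1S,2R,3R)-2-[(1E)-3-{[tert-butyl(dimethyl)silyl]oxy}prop-1-en-1-yl]-1-[(2E,4R)-1-{[tert-butyl(diphenyl)silyl]oxy}-4,8-dimethylnona-2,7-dien-3-yl]-3-methylcyclobutan-1-ol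
Product: 22 (3R,4Z,6R,7R,8S)-6-({[tert-butyl(dimethyl)silyl]oxy}methyl)-7-({[tert-butyl(diphenyl)silyl]oxy}methyl)-3-methyl-8-[(2R)-6-methylhept-5-en-2-yl]cyclooct-4-en-1-one, via potassium alkoxide 20 (not isolated), via potassium enolate 21 (not isolated)
Conditions: KH (1.5 equiv), 18-crown-6 (1.5 equiv), THF, 0 °C → rt; then MeOH, rt; aq. NH4Cl
Reagents that add atoms: none
Why: KH with 18-crown-6 turns carbinol 19 into the dissociated potassium alkoxide 20, in which the oxyanion on C1 weakens the C1–C4 cyclobutane bond and sets off a concerted [3,3] sigmatropic shift of the 1,5-diene C7=C8–C1(O−)–C4–C5=C6, the anionic oxy-Cope rearrangement established for cis-1,2-dialkenylcyclobutanols. The eight-membered ring closes by ring expansion: C6–C7 forms between the two alkene termini in a boat-shaped array with both alkenyl groups folded over the four-membered ring while C1–C4 breaks, and relief of ring strain together with formation of enolate 21 makes the step irreversible. The boat array gives the C4=C5 alkene as Z, and because both termini carry their CH2OSi groups in the outward (E) positions, these end up cis to each other and to the C3 methyl group at C6 and C7, two centres that are deleted later by the butenolide alkene. C8 is fixed on work-up, where the methoxide left by the methanol quench equilibrates the α-centre so that the side chain lies trans to the C7 substituent; C3 is not touched. The step needs the concerted [3,3] path to win over a [1,3] shift and over simple β-scission, which is secured by the cis relationship of the alkenyl groups and by their E geometry, which leaves only hydrogens inside the boat.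

**Endgame**

Step 14
Reactants: 22 (3R,4Z,6R,7R,8S)-6-({[tert-butyl(dimethyl)silyl]oxy}methyl)-7-({[tert-butyl(diphenyl)silyl]oxy}methyl)-3-methyl-8-[(2R)-6-methylhept-5-en-2-yl]cyclooct-4-en-1-one
Product: 23 (1R,3R,4Z,6R,7R,8S)-6-({[tert-butyl(dimethyl)silyl]oxy}methyl)-7-({[tert-butyl(diphenyl)silyl]oxy}methyl)-3-methyl-8-[(2R)-6-methylhept-5-en-2-yl]cyclooct-4-en-1-ol
Conditions: LiBH(s-Bu)3, THF, −78 °C; NaOH, H2O2 work-up
Reagents that add atoms: none
Why: Steric approach control in a bulky trialkylborohydride reduction should deliver hydride to the carbonyl face opposite the branched C8 substituent and so place the C1 hydroxyl cis to the side chain (1R).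

Step 15
Reactants: 23 (1R,3R,4Z,6R,7R,8S)-6-({[tert-butyl(dimethyl)silyl]oxy}methyl)-7-({[tert-butyl(diphenyl)silyl]oxy}methyl)-3-methyl-8-[(2R)-6-methylhept-5-en-2-yl]cyclooct-4-en-1-ol
Product: 24 (1R,3R,4S,5S,6R,7R,8S)-cyclopropane-fused alcohol (bicyclo[6.1.0]nonane skeleton, plan numbering): C1–OH, C3–CH3, C4–C9–C5 cyclopropane, C6–CH2OTBS, C7–CH2OTBDPS, C8 (2R)-6-methylhept-5-en-2-yl
Conditions: Et2Zn (2.2 equiv), CH2I2 (4.4 equiv), CH2Cl2, −15 → 0 °C
Reagents that add atoms: diiodomethane, ICI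
Why: Simmons–Smith cyclopropanation (Et2Zn/CH2I2 variant) directed by the zinc alkoxide of the C1 hydroxyl across the ring is expected to add CH2 stereospecifically to the face of the Z-alkene that carries the hydroxyl, which is also the face away from the C3 methyl and C6 silyloxymethyl groups, and proximity to the alkoxide should favour the ring alkene over the side-chain alkene.

Step 16
Reactants: 24 cyclopropane-fused alcohol with TBS and TBDPS ethers
Product: 25 (1R,3R,4S,5S,6R,7R,8S)-diol: as 24 with C6–CH2OH free, C7–CH2OTBDPS kept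
Conditions: camphorsulfonic acid (0.1 equiv), MeOH–CH2Cl2 (1:1), 0 °C
Reagents that add atoms: none
Why: Acid-catalysed methanolysis cleaves a primary TBS ether much faster than a primary TBDPS ether, which frees only the C6 arm.

Step 17
Reactants: 25 diol with C6–CH2OH and C1–OH free
Product: 26 (1R,3R,4S,5S,6R,7S,8S)-hydroxy acid: as 25 with CO2H on C6
Conditions: TEMPO (0.2 equiv), PhI(OAc)2 (2.2 equiv), MeCN–H2O (1:1), rt
Reagents that add atoms: water, O
Why: Oxoammonium (TEMPO) oxidation is selective for the primary alcohol and carries it through the aldehyde hydrate to the acid while the hindered secondary C1 hydroxyl is left.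

Step 18
Reactants: 26 hydroxy acid with C7–CH2OTBDPS
Product: 28 (1R,3R,4S,5S,6R,7S,8S)-hydroxy lactone: cis-fused γ-lactone C6–C(=O)–O–CH2–C7 on the cyclopropane-fused eight-membered ring, C1–OH free, via hydroxy acid 27 (not isolated)
Conditions: Bu4NF, THF, rt; then 1 M HCl to pH 2, rt
Reagents that add atoms: none
Why: Fluoride desilylation frees the C7 hydroxymethyl group, which is cis to the C6 carboxyl and should close the γ-lactone on acidification (lactonisation).

Step 19
Reactants: 28 hydroxy lactone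
Product: 30 α-phenylselanyl lactone: as 28 with PhSe on C6 in place of H, cis to C7–H, via dilithium alkoxide enolate 29 (not isolated)
Conditions: LiN(iPr)2 (2.3 equiv), THF, −78 °C; PhSeBr (1.2 equiv), −78 °C
Reagents that add atoms: benzeneselenenyl bromide, Br[Se]c1ccccc1
Why: α-Selenenylation of the lactone enolate (the C1 alkoxide is a spectator) should bring selenium in on the face anti to the C7–C8 bond, that is cis to C7–H, keeping the cis ring fusion.

Step 20
Reactants: 30 α-phenylselanyl lactone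
Product: 32 (1R,3R,4S,5S,8S)-hydroxy butenolide: C6=C7 butenolide (C=O on C6, OCH2 on C7), C1–OH free, C8 (2R)-6-methylhept-5-en-2-yl, via selenoxide 31 (not isolated)
Conditions: NaIO4, NaHCO3, THF–MeOH–H2O, 0 °C → rt
Reagents that add atoms: none
Why: Selenoxide syn-elimination can only take the syn β-hydrogen on C7, which gives the tetrasubstituted butenolide and removes the C6 and C7 centres, and periodate is used so that no peracid reaches the side-chain alkene.

Step 21
Reactants: 32 hydroxy butenolide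
Product: 33 (1R,3R,4S,5S,8S)-acetate: as 32 with C1–OAc
Conditions: Ac2O, DMAP (cat.), pyridine, CH2Cl2, rt
Reagents that add atoms: acetic anhydride, CC(=O)OC(C)=O
Why: Nucleophile-catalysed acylation of the secondary alcohol installs the acetate only after all strong-base steps are over.

Step 22
Reactants: 33 acetate with (2R)-6-methylhept-5-en-2-yl side chain
Product: 34 CNP0205234.1: (1R,3R,4S,5S,8S)-acetate with (2R,4E)-6-hydroperoxy-6-methylhept-4-en-2-yl side chain
Conditions: O2, hν (visible), tetraphenylporphyrin (cat.), CH2Cl2, 0 °C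
Reagents that add atoms: dioxygen, O=O
Why: Schenck ene reaction of singlet oxygen with the trisubstituted alkene takes an allylic hydrogen from its disubstituted side, and abstraction from the CH2 group gives the tertiary hydroperoxide with the E double bond, the secondary regioisomer from methyl abstraction being removed by chromatography while the electron-poor butenolide is inert.

**Compound list**

1 | (R)-citronellal, (3R)-3,7-dimethyloct-6-enal | O=CC[C@H](C)CCC=C(C)C | starting material
2 | (3R)-3,7-dimethylocta-1,6-dien-1-yl nonafluorobutane-1-sulfonate (E/Z mixture) | FC(F)(F)C(F)(F)C(F)(F)C(F)(F)S(=O)(=O)OC=C[C@H](C)CCC=C(C)C | intermediate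
3 | (3R)-3,7-dimethyloct-6-en-1-yne | C#C[C@H](C)CCC=C(C)C | intermediate
4 | [(3R)-3,7-dimethyloct-6-en-1-yn-1-yl]lithium | [Li]C#C[C@H](C)CCC=C(C)C | intermediate
5 | ethyl (4R)-4,8-dimethylnon-7-en-2-ynoate | CCOC(=O)C#C[C@H](C)CCC=C(C)C | intermediate
6 | ethyl (2E,4R)-4,8-dimethyl-3-(trimethylstannyl)nona-2,7-dienoate | CCOC(=O)/C=C(/[Sn](C)(C)C)[C@H](C)CCC=C(C)C | intermediate
7 | (2E,4R)-4,8-dimethyl-3-(trimethylstannyl)nona-2,7-dien-1-ol | OC/C=C(/[Sn](C)(C)C)[C@H](C)CCC=C(C)C | intermediate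
8 | tert-butyl{[(2E,4R)-4,8-dimethyl-3-(trimethylstannyl)nona-2,7-dien-1-yl]oxy}diphenylsilane | CC(C)(C)[Si](OC/C=C(/[Sn](C)(C)C)[C@H](C)CCC=C(C)C)(c1ccccc1)c1ccccc1 | intermediate
9 | 3-[(2E)-but-2-enoyl]-1,3-oxazolidin-2-one | C/C=C/C(=O)N1CCOC1=O | starting material
10 | 1,1-bis(methylsulfanyl)ethene | C=C(SC)SC | starting material
11 | 3-{[(1R,4R)-4-methyl-2,2-bis(methylsulfanyl)cyclobutyl]carbonyl}-1,3-oxazolidin-2-one | CSC1(SC)C[C@@H](C)[C@@H]1C(=O)N1CCOC1=O | intermediate
12 | [(1R,4R)-4-methyl-2,2-bis(methylsulfanyl)cyclobutyl]methanol | CSC1(SC)C[C@@H](C)[C@@H]1CO | intermediate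
13 | (1R,4R)-4-methyl-2,2-bis(methylsulfanyl)cyclobutane-1-carbaldehyde | CSC1(SC)C[C@@H](C)[C@@H]1C=O | intermediate
14 | ethyl (2E)-3-[(1R,4R)-4-methyl-2,2-bis(methylsulfanyl)cyclobutyl]prop-2-enoate | CSC1(SC)C[C@@H](C)[C@@H]1/C=C/C(=O)OCC | intermediate
15 | (2E)-3-[(1R,4R)-4-methyl-2,2-bis(methylsulfanyl)cyclobutyl]prop-2-en-1-ol | CSC1(SC)C[C@@H](C)[C@@H]1/C=C/CO | intermediate
16 | tert-butyl(dimethyl){[(2E)-3-[(1R,4R)-4-methyl-2,2-bis(methylsulfanyl)cyclobutyl]prop-2-en-1-yl]oxy}silane | CSC1(SC)C[C@@H](C)[C@@H]1/C=C/CO[Si](C)(C)C(C)(C)C | intermediate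
17 | (2R,3R)-2-[(1E)-3-{[tert-butyl(dimethyl)silyl]oxy}prop-1-en-1-yl]-3-methylcyclobutan-1-one | O=C1C[C@@H](C)[C@@H]1/C=C/CO[Si](C)(C)C(C)(C)C | intermediate
18 | [(2Z,4R)-1-{[tert-butyl(diphenyl)silyl]oxy}-4,8-dimethylnona-2,7-dien-3-yl]lithium (Li trans to CH2OSi; geometry of 8 retained) | [Li]/C(=C/CO[Si](c1ccccc1)(c1ccccc1)C(C)(C)C)[C@H](C)CCC=C(C)C | intermediate
19 | (1S,2R,3R)-2-[(1E)-3-{[tert-butyl(dimethyl)silyl]oxy}prop-1-en-1-yl]-1-[(2E,4R)-1-{[tert-butyl(diphenyl)silyl]oxy}-4,8-dimethylnona-2,7-dien-3-yl]-3-methylcyclobutan-1-ol | O[C@@]1(/C(=C/CO[Si](c2ccccc2)(c2ccccc2)C(C)(C)C)[C@H](C)CCC=C(C)C)C[C@@H](C)[C@@H]1/C=C/CO[Si](C)(C)C(C)(C)C | intermediate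
20 | potassium alkoxide of 19 | [K+].[O-][C@@]1(/C(=C/CO[Si](c2ccccc2)(c2ccccc2)C(C)(C)C)[C@H](C)CCC=C(C)C)C[C@@H](C)[C@@H]1/C=C/CO[Si](C)(C)C(C)(C)C | intermediate
21 | potassium (3R,4Z,6R,7R)-6-({[tert-butyl(dimethyl)silyl]oxy}methyl)-7-({[tert-butyl(diphenyl)silyl]oxy}methyl)-3-methyl-8-[(2R)-6-methylhept-5-en-2-yl]cycloocta-1(8),4-dien-1-olate | [K+].[O-]C=1C[C@@H](C)/C=C\[C@@H](CO[Si](C)(C)C(C)(C)C)[C@@H](CO[Si](c2ccccc2)(c2ccccc2)C(C)(C)C)C=1[C@H](C)CCC=C(C)C | intermediate
22 | (3R,4Z,6R,7R,8S)-6-({[tert-butyl(dimethyl)silyl]oxy}methyl)-7-({[tert-butyl(diphenyl)silyl]oxy}methyl)-3-methyl-8-[(2R)-6-methylhept-5-en-2-yl]cyclooct-4-en-1-one | O=C1C[C@@H](C)/C=C\[C@@H](CO[Si](C)(C)C(C)(C)C)[C@@H](CO[Si](c2ccccc2)(c2ccccc2)C(C)(C)C)[C@@H]1[C@H](C)CCC=C(C)C | intermediate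
23 | (1R,3R,4Z,6R,7R,8S)-6-({[tert-butyl(dimethyl)silyl]oxy}methyl)-7-({[tert-butyl(diphenyl)silyl]oxy}methyl)-3-methyl-8-[(2R)-6-methylhept-5-en-2-yl]cyclooct-4-en-1-ol | O[C@@H]1C[C@@H](C)/C=C\[C@@H](CO[Si](C)(C)C(C)(C)C)[C@@H](CO[Si](c2ccccc2)(c2ccccc2)C(C)(C)C)[C@@H]1[C@H](C)CCC=C(C)C | intermediate
24 | (1R,3R,4S,5S,6R,7R,8S)-cyclopropane-fused alcohol (plan numbering): C1–OH, C6–CH2OTBS, C7–CH2OTBDPS | O[C@@H]1C[C@@H](C)[C@@H]2C[C@@H]2[C@@H](CO[Si](C)(C)C(C)(C)C)[C@@H](CO[Si](c3ccccc3)(c3ccccc3)C(C)(C)C)[C@@H]1[C@H](C)CCC=C(C)C | intermediate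
25 | (1R,3R,4S,5S,6R,7R,8S)-diol: C1–OH, C6–CH2OH, C7–CH2OTBDPS | O[C@@H]1C[C@@H](C)[C@@H]2C[C@@H]2[C@@H](CO)[C@@H](CO[Si](c3ccccc3)(c3ccccc3)C(C)(C)C)[C@@H]1[C@H](C)CCC=C(C)C | intermediate
26 | (1R,3R,4S,5S,6R,7S,8S)-hydroxy acid: C1–OH, C6–CO2H, C7–CH2OTBDPS | O[C@@H]1C[C@@H](C)[C@@H]2C[C@@H]2[C@@H](C(=O)O)[C@@H](CO[Si](c3ccccc3)(c3ccccc3)C(C)(C)C)[C@@H]1[C@H](C)CCC=C(C)C | intermediate
27 | (1R,3R,4S,5S,6R,7S,8S)-dihydroxy acid: C1–OH, C6–CO2H, C7–CH2OH | O[C@@H]1C[C@@H](C)[C@@H]2C[C@@H]2[C@@H](C(=O)O)[C@@H](CO)[C@@H]1[C@H](C)CCC=C(C)C | intermediate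
28 | (1R,3R,4S,5S,6R,7S,8S)-hydroxy lactone: cis-fused γ-lactone C6–C(=O)–O–CH2–C7, C1–OH | O[C@@H]1C[C@@H](C)[C@@H]2C[C@@H]2[C@H]3C(=O)OC[C@H]3[C@@H]1[C@H](C)CCC=C(C)C | intermediate
29 | dilithium C1 alkoxide and lactone enolate of 28 | [Li+].[Li+].[O-][C@@H]1C[C@@H](C)[C@@H]2C[C@@H]2C3=C([O-])OC[C@H]3[C@@H]1[C@H](C)CCC=C(C)C | intermediate
30 | α-phenylselanyl lactone: 28 with PhSe on C6, cis to C7–H | O[C@@H]1C[C@@H](C)[C@@H]2C[C@@H]2[C@@]3([Se]c4ccccc4)C(=O)OC[C@H]3[C@@H]1[C@H](C)CCC=C(C)C | intermediate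
31 | selenoxide of 30 | O[C@@H]1C[C@@H](C)[C@@H]2C[C@@H]2[C@@]3([Se](=O)c4ccccc4)C(=O)OC[C@H]3[C@@H]1[C@H](C)CCC=C(C)C | intermediate
32 | (1R,3R,4S,5S,8S)-hydroxy butenolide: C6=C7, C1–OH, C8 (2R)-6-methylhept-5-en-2-yl | O[C@@H]1C[C@@H](C)[C@@H]2C[C@@H]2C2=C(COC2=O)[C@@H]1[C@H](C)CCC=C(C)C | intermediate
33 | (1R,3R,4S,5S,8S)-acetate of 32 | CC(=O)O[C@@H]1C[C@@H](C)[C@@H]2C[C@@H]2C2=C(COC2=O)[C@@H]1[C@H](C)CCC=C(C)C | intermediate
34 | CNP0205234.1: (1R,3R,4S,5S,8S)-acetate with (2R,4E)-6-hydroperoxy-6-methylhept-4-en-2-yl on C8 | CC(=O)O[C@@H]1C[C@@H](C)[C@@H]2C[C@@H]2C2=C(COC2=O)[C@@H]1[C@H](C)C/C=C/C(C)(C)OO | target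

**Totals**

Total step count: 22 (fragment 1: steps 1–5; fragment 2: steps 6–11; coupling, key step and endgame: steps 12–22).
Longest linear sequence: 17 steps (steps 6–22, from imide 9).

**The three steps most likely to fail**

Step 12. The alkenyllithium may approach the ketone anti to the neighbouring alkenyl group, which would place the two alkenyl groups trans, or it may deprotonate the ketone. The fallback sets out from 17 and 8 as before and uses the (1R,2R,3R) C1-epimeric trans-dialkenyl cyclobutanol F1 instead of discarding it. Heated with KH and 18-crown-6 in THF at reflux, F1 gives the potassium alkoxide of the trans-dialkenyl carbinol F2, which cannot reach the boat array. Alkoxides of trans-1,2-dialkenylcyclobutanols are known to expand instead by heterolysis of the C1–C4 bond to the open-chain potassium enone allyl anion F3 and conjugate re-closure of C6 onto C7. This leads to enolate 21 and, after the methanol quench, comes back to the route at ketone 22.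

Step 15. Methylene transfer may go to the electron-rich side-chain alkene, or to the upper face of the ring alkene if the zinc alkoxide does not reach across the ring. The fallback sets out from 23 and uses diazomethane with catalytic Pd(OAc)2 in Et2O at 0 °C. This carbene transfer discriminates by alkene substitution (the Z-1,2-disubstituted ring alkene reacts, the trisubstituted alkene does not) and should approach the less hindered lower face. It comes back directly at 24; no new compound arises on this path (F0).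

Step 14. Hydride delivery to the lower face of the flexible eight-membered ketone would give the C1 epimer. The fallback sets out from 22: the (1S,3R,4Z,6R,7R,8S) C1-epimeric cyclooctenol F4 is inverted under Mitsunobu conditions (4-nitrobenzoic acid, PPh3, diisopropyl azodicarboxylate, toluene, 0 °C → rt) to the (1R,3R,4Z,6R,7R,8S)-cyclooctenyl 4-nitrobenzoate F5. Methanolysis of F5 (K2CO3, MeOH) comes back to the route at 23.

**Further compounds**

F1 | step 12 | (1R,2R,3R)-2-[(1E)-3-{[tert-butyl(dimethyl)silyl]oxy}prop-1-en-1-yl]-1-[(2E,4R)-1-{[tert-butyl(diphenyl)silyl]oxy}-4,8-dimethylnona-2,7-dien-3-yl]-3-methylcyclobutan-1-ol | O[C@]1(/C(=C/CO[Si](c2ccccc2)(c2ccccc2)C(C)(C)C)[C@H](C)CCC=C(C)C)C[C@@H](C)[C@@H]1/C=C/CO[Si](C)(C)C(C)(C)C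
F2 | step 12 | potassium alkoxide of F1 | [K+].[O-][C@]1(/C(=C/CO[Si](c2ccccc2)(c2ccccc2)C(C)(C)C)[C@H](C)CCC=C(C)C)C[C@@H](C)[C@@H]1/C=C/CO[Si](C)(C)C(C)(C)C
F3 | step 12 | open-chain potassium enone allyl anion (C1–C4 cleaved: C1 ketone conjugated to C8=C7, carbanion at C4 allylic to C5=C6) | [K+].O=C(C[C@@H](C)[CH-]/C=C/CO[Si](C)(C)C(C)(C)C)/C(=C/CO[Si](c1ccccc1)(c1ccccc1)C(C)(C)C)[C@H](C)CCC=C(C)C
F0 | step 15 | none | none
F4 | step 14 | (1S,3R,4Z,6R,7R,8S)-6-({[tert-butyl(dimethyl)silyl]oxy}methyl)-7-({[tert-butyl(diphenyl)silyl]oxy}methyl)-3-methyl-8-[(2R)-6-methylhept-5-en-2-yl]cyclooct-4-en-1-ol | O[C@H]1C[C@@H](C)/C=C\[C@@H](CO[Si](C)(C)C(C)(C)C)[C@@H](CO[Si](c2ccccc2)(c2ccccc2)C(C)(C)C)[C@@H]1[C@H](C)CCC=C(C)C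
F5 | step 14 | (1R,3R,4Z,6R,7R,8S)-6-({[tert-butyl(dimethyl)silyl]oxy}methyl)-7-({[tert-butyl(diphenyl)silyl]oxy}methyl)-3-methyl-8-[(2R)-6-methylhept-5-en-2-yl]cyclooct-4-en-1-yl 4-nitrobenzoate | [O-][N+](=O)c1ccc(cc1)C(=O)O[C@@H]1C[C@@H](C)/C=C\[C@@H](CO[Si](C)(C)C(C)(C)C)[C@@H](CO[Si](c2ccccc2)(c2ccccc2)C(C)(C)C)[C@@H]1[C@H](C)CCC=C(C)C
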